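## Retrosynthetic overview
1. The target comes from borohydride release of an anti-aldol imide. The C7''–C8'' bond is made by an auxiliary-controlled anti-aldol of vanillin with the (aryloxy)acetyl imide of (−)-pinoresinol.
2. That imide comes from mono-O-alkylation of C2-symmetric (−)-pinoresinol with an N-bromoacetyl oxazolidinone. The two phenols are equivalent, so either gives the same product.
3. Both tetrahydrofuran rings close together by double cyclodehydration of a hexaol, which LiAlH4 releases from an enantiopure diaryl dilactone.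
4. The dilactone comes from succinyl bis[(R)-oxazolidinone] and 2 vanillin isobutyrate in a one-pot double syn-aldol and double auxiliary-expelling lactonisation (2 C–C bonds, 2 C–O bonds, 4 stereocentres, 2 rings).
5. Ring order: two lactone rings at once, then opened, then two THF rings at once. The side chain adds no ring.

Assumption: the SMILES decodes as the (7R,8S,7'R,8'S)-furofuran, which is the (−)-pinoresinol series, carrying an erythro-(7''R,8''S)-guaiacylglycerol unit on O-4 (lignan numbering); simple Li/K/Al salts and B–O aldolates of numbered compounds are counted with the parent compound.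

## Route

Step 1
Reactants: 1 (R)-4-benzyl-1,3-oxazolidin-2-one (2 equiv); 2 succinyl chloride
Product: 3 1,4-bis[(4R)-4-benzyl-2-oxo-1,3-oxazolidin-3-yl]butane-1,4-dione
Conditions: n-BuLi (2.05 equiv), THF, −78 °C; then 2 (1.0 equiv), −78 °C → rt
Reagents that add atoms: none
Why: This is a standard N-acylation of a lithiated Evans oxazolidinone, done here twice on a diacid chloride, and it creates no new stereocentre.

Step 2
Reactants: 3 succinyl bis-imide; 4 vanillin isobutyrate (4-formyl-2-methoxyphenyl 2-methylpropanoate, 2.5 equiv)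
Product: 7 (3R,3aR,6R,6aR)-3,6-bis[4-(isobutyryloxy)-3-methoxyphenyl]tetrahydrofuro[3,4-c]furan-1,4-dione (cis-fused dilactone with both aryl groups exo), via bis(boron enolate) 5 (not isolated), via bis-aldol 6 (not isolated)
Conditions: Bu2BOTf (2.4 equiv), i-Pr2NEt (2.8 equiv), CH2Cl2, 0 °C; 4, −78 → 0 °C; pH 7 buffer/MeOH/30% H2O2, 0 °C → rt; crude stirred with cat. Et3N, CH2Cl2, rt until both lactones are closed
Reagents that add atoms: dibutylboron triflate, CCCCB(CCCC)OS(=O)(=O)C(F)(F)F (its Bu2B groups sit only in 5 and are gone in 6 and 7)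
Why: Proposed new method: double soft enolisation gives the (Z,Z)-bis(boron enolate) 5, each terminus adds to 4 through the Evans Zimmerman–Traxler chair (the (R)-auxiliary fixes C8/C8', the Z geometry fixes the 7,8- and 7',8'-syn relations, which is exactly the aryl-exo pattern of pinoresinol), and in the freed bis-aldol 6 each benzylic OH lies γ to the other, activated N-acyl carbonyl, so two 5-exo-trig lactonisations expel both auxiliaries and close the cis-fused dilactone, while adducts with a mis-set C8/C8' pair cannot close the second ring and are left behind; the closest known reaction types are the Evans syn-aldol/lactonisation of succinate half-imides to paraconic lactones and the racemic double aldol of succinate dianions or bis(silyl ketene acetals) with ArCHO to 2,6-diaryl dilactones.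

Step 3
Reactants: 7 exo/exo dilactone
Product: 9 (−)-pinoresinol (7R,8S,7'R,8'S), via hexaol 8 (not isolated)
Conditions: LiAlH4 (6 equiv), THF, 0 → 50 °C; then 2 M aq HCl to pH 1–2, THF/H2O, rt, 1–3 h (stopped at full conversion)
Reagents that add atoms: none
Why: Hydride reduction of both lactones, and of both aryl esters so that the phenols are freed without a separate step, followed by acid-catalysed double cyclodehydration through p-hydroxybenzyl cation/quinone-methide intermediates is the classical dilactone → tetraol → furofuran sequence; C8/C8' are untouched and each primary OH closes on the C7 face that puts the aryl group trans to the neighbouring C8–C9 bond (exo), the same kinetic outcome as closure of an 8–8' bis-quinone methide, so C7/C7' end up R.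

Step 4
Reactants: 10 (S)-4-benzyl-1,3-oxazolidin-2-one; 11 bromoacetyl bromide
Product: 12 (4S)-4-benzyl-3-(bromoacetyl)-1,3-oxazolidin-2-one
Conditions: n-BuLi (1.0 equiv), THF, −78 °C; then 11 (1.1 equiv), −78 → 0 °C
Reagents that add atoms: none
Why: In this N-acylation of the lithiated oxazolidinone the acyl bromide reacts far faster than the alkyl bromide, and no new stereocentre forms.

Step 5
Reactants: 9 (−)-pinoresinol (1.5 equiv); 12 bromoacetyl imide (1.0 equiv)
Product: 13 (4S)-4-benzyl-3-{[(−)-pinoresinol-4-O-yl]acetyl}-1,3-oxazolidin-2-one (second phenol free)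
Conditions: K2CO3 (1.1 equiv), acetone, rt; excess 9 recovered
Reagents that add atoms: none
Why: This is a Williamson ether synthesis in which SN2 at the activated α-bromo imide outruns acyl attack, the C2 symmetry of 9 means either phenol gives the same mono-ether, the excess of 9 limits bis-alkylation, and no stereocentre is touched.

Step 6
Reactants: 13 aryloxyacetyl imide; 14 vanillin (1.5 equiv)
Product: 18 (4S)-4-benzyl-3-[(2R,3R)-3-hydroxy-3-(4-hydroxy-3-methoxyphenyl)-2-((−)-pinoresinol-4-O-yl)propanoyl]-1,3-oxazolidin-2-one (anti-aldol imide), via O-TMS-vanillin 15 (not isolated), via silylated imide 16 (not isolated), via tris-TMS aldol adduct 17 (not isolated)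
Conditions: MgCl2 (0.3 equiv), Et3N (7 equiv), TMSCl (5 equiv), EtOAc, 23 °C, 24–48 h; then AcOH/THF/H2O, rt
Reagents that add atoms: chlorotrimethylsilane, C[Si](C)(C)Cl (its Me3Si groups sit only in 15–17 and are gone in 18)
Why: Proposed new method: the Evans MgCl2/Et3N/TMSCl anti-aldol, known for N-propionyl oxazolidinones with electron-rich aromatic aldehydes, is extended to an aryloxyacetyl imide while the same TMSCl/Et3N masks both free phenols in situ; the Mg-chelated (Z)-enolate of the (S)-imide is attacked on the face away from the benzyl group (the same sense as chelate-controlled alkylation, which sets C8''), the anti relation that sets C7'' as R comes from the boat-type addition locked by irreversible silylation of the Mg aldolate, and it is reinforced by the intrinsic erythro preference of metal-chelated aryloxyacetate enolates toward benzaldehydes.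

Step 7
Reactants: 18 anti-aldol imide
Product: 19 target, (1R,2S)-1-(4-hydroxy-3-methoxyphenyl)-2-{4-[(1R,3aS,4R,6aS)-4-(4-hydroxy-3-methoxyphenyl)tetrahydro-1H,3H-furo[3,4-c]furan-1-yl]-2-methoxyphenoxy}propane-1,3-diol
Conditions: NaBH4 (6 equiv), THF/H2O 4:1, 0 °C → rt
Reagents that add atoms: none
Why: Borohydride reductive cleavage of the N-acyl oxazolidinone turns the exocyclic C=O into CH2OH and releases the auxiliary without touching C7''/C8'', and the C8'' label changes from R to S only because the CIP priorities change.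

## Compound list
1 | (R)-4-benzyl-1,3-oxazolidin-2-one | O=C1OC[C@@H](Cc2ccccc2)N1 | starting material
2 | succinyl chloride | O=C(Cl)CCC(=O)Cl | starting material
3 | 1,4-bis[(4R)-4-benzyl-2-oxo-1,3-oxazolidin-3-yl]butane-1,4-dione | O=C(CCC(=O)N1[C@H](Cc2ccccc2)COC1=O)N1[C@H](Cc2ccccc2)COC1=O | intermediate
4 | vanillin isobutyrate | COc1cc(C=O)ccc1OC(=O)C(C)C | starting material
5 | (1Z,3Z)-1,4-bis(dibutylboryloxy)-1,4-bis[(4R)-4-benzyl-2-oxooxazolidin-3-yl]buta-1,3-diene | CCCCB(CCCC)O/C(=C\C=C(/OB(CCCC)CCCC)N1[C@H](Cc2ccccc2)COC1=O)N1[C@H](Cc2ccccc2)COC1=O | intermediate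
6 | (2R,3R)-2,3-bis{(R)-hydroxy[4-(isobutyryloxy)-3-methoxyphenyl]methyl}-1,4-bis[(4R)-4-benzyl-2-oxooxazolidin-3-yl]butane-1,4-dione | COc1cc([C@H](O)[C@H](C(=O)N2[C@H](Cc3ccccc3)COC2=O)[C@@H](C(=O)N2[C@H](Cc3ccccc3)COC2=O)[C@@H](O)c2ccc(OC(=O)C(C)C)c(OC)c2)ccc1OC(=O)C(C)C | intermediate
7 | (3R,3aR,6R,6aR)-3,6-bis[4-(isobutyryloxy)-3-methoxyphenyl]tetrahydrofuro[3,4-c]furan-1,4-dione | COc1cc([C@@H]2OC(=O)[C@@H]3[C@H]2C(=O)O[C@H]3c2ccc(OC(=O)C(C)C)c(OC)c2)ccc1OC(=O)C(C)C | intermediate
8 | (1R,2S,3S,4R)-1,4-bis(4-hydroxy-3-methoxyphenyl)-2,3-bis(hydroxymethyl)butane-1,4-diol | COc1cc([C@H](O)[C@H](CO)[C@@H](CO)[C@@H](O)c2ccc(O)c(OC)c2)ccc1O | intermediate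
9 | (−)-pinoresinol, 4,4'-[(1R,3aS,4R,6aS)-tetrahydro-1H,3H-furo[3,4-c]furan-1,4-diyl]bis(2-methoxyphenol) | COc1cc([C@@H]2OC[C@@H]3[C@H]2CO[C@H]3c2ccc(O)c(OC)c2)ccc1O | intermediate
10 | (S)-4-benzyl-1,3-oxazolidin-2-one | O=C1OC[C@H](Cc2ccccc2)N1 | starting material
11 | bromoacetyl bromide | BrCC(Br)=O | starting material
12 | (4S)-4-benzyl-3-(bromoacetyl)-1,3-oxazolidin-2-one | O=C(CBr)N1[C@@H](Cc2ccccc2)COC1=O | intermediate
13 | (4S)-4-benzyl-3-({4-[(1R,3aS,4R,6aS)-4-(4-hydroxy-3-methoxyphenyl)tetrahydro-1H,3H-furo[3,4-c]furan-1-yl]-2-methoxyphenoxy}acetyl)-1,3-oxazolidin-2-one | O=C(COc1ccc([C@@H]2OC[C@@H]3[C@H]2CO[C@H]3c2ccc(O)c(OC)c2)cc1OC)N1[C@@H](Cc2ccccc2)COC1=O | intermediate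
14 | vanillin | COc1cc(C=O)ccc1O | starting material
15 | 3-methoxy-4-(trimethylsilyloxy)benzaldehyde | COc1cc(C=O)ccc1O[Si](C)(C)C | intermediate
16 | phenol O-TMS ether of 13 | O=C(COc1ccc([C@@H]2OC[C@@H]3[C@H]2CO[C@H]3c2ccc(O[Si](C)(C)C)c(OC)c2)cc1OC)N1[C@@H](Cc2ccccc2)COC1=O | intermediate
17 | tris-O-TMS ether of 18 (both phenols and the C7'' oxygen) | COc1cc([C@@H](O[Si](C)(C)C)[C@H](C(=O)N2[C@@H](Cc3ccccc3)COC2=O)Oc2ccc([C@@H]3OC[C@@H]4[C@H]3CO[C@H]4c3ccc(O[Si](C)(C)C)c(OC)c3)cc2OC)ccc1O[Si](C)(C)C | intermediate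
18 | (4S)-4-benzyl-3-[(2R,3R)-3-hydroxy-3-(4-hydroxy-3-methoxyphenyl)-2-{4-[(1R,3aS,4R,6aS)-4-(4-hydroxy-3-methoxyphenyl)tetrahydro-1H,3H-furo[3,4-c]furan-1-yl]-2-methoxyphenoxy}propanoyl]-1,3-oxazolidin-2-one | COc1cc([C@@H](O)[C@H](C(=O)N2[C@@H](Cc3ccccc3)COC2=O)Oc2ccc([C@@H]3OC[C@@H]4[C@H]3CO[C@H]4c3ccc(O)c(OC)c3)cc2OC)ccc1O | intermediate
19 | CNP0172915.1, (−)-pinoresinol 4-O-[erythro-(7''R,8''S)-guaiacylglycerol-8''-yl] ether | COc1cc([C@@H](O)[C@H](CO)Oc2ccc([C@@H]3OC[C@@H]4[C@H]3CO[C@H]4c3ccc(O)c(OC)c3)cc2OC)ccc1O | target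

## Count and risks
Total step count: 7. Longest linear sequence: 6 (steps 1, 2, 3, 5, 6, 7). Step 4 is a one-step side branch.

**Step 2 (double aldol and double lactonisation).** The second enolisation or the hindered second aldol may stall at the mono-adduct.

- The fallback sets out from 4 and comes back at 7. It sets the stereocentres by catalytic asymmetric reduction instead of by aldol addition.
- Roskamp homologation of 4 with ethyl diazoacetate (cat. NbCl5, CH2Cl2) gives ethyl 3-[4-(isobutyryloxy)-3-methoxyphenyl]-3-oxopropanoate F1.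
- NaH and then I2 (0.5 equiv) in THF couples two enolates to diethyl 2,3-bis[4-(isobutyryloxy)-3-methoxybenzoyl]succinate F2, a stereolabile dl/meso mixture.
- Double Noyori–Ikariya transfer hydrogenation with RuCl(p-cymene)[(R,R)-TsDPEN] in HCO2H/Et3N makes both carbinols R.
- The acidic α-carbons equilibrate (dynamic kinetic resolution). The first lactone prefers aryl trans to its neighbour, and the cis ring fusion then dictates the last centre.
- Both γ-hydroxy esters lactonise in the same pot to 7.

**Step 6 (Mg-catalysed anti-aldol on an aryloxyacetyl imide).** The anti/syn ratio or the facial sense may not carry over from the propionyl series.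

- The fallback sets out from 9, with help from 1, 11 and 4, and comes back at 19. It uses the well-proven boron syn-aldol followed by inversion of the carbinol.
- Compounds 1 and 11 (n-BuLi, THF) give (4R)-4-benzyl-3-(bromoacetyl)-1,3-oxazolidin-2-one F4.
- F4 alkylates 9 (K2CO3, acetone) to the (4R)-auxiliary analogue of 13, (4R)-4-benzyl-3-{[(−)-pinoresinol-4-O-yl]acetyl}-1,3-oxazolidin-2-one F5.
- Bu2BOTf/i-Pr2NEt is used with one extra equivalent, which ties up the free phenol as a borinate. Addition of 4 then gives the Evans syn adduct, the (2R,3S)-3-hydroxy-3-[4-(isobutyryloxy)-3-methoxyphenyl]-2-aryloxypropanoyl imide F6.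
- Mitsunobu inversion at the benzylic carbon (PPh3, DIAD, 4-nitrobenzoic acid) gives the (2R,3R)-4-nitrobenzoate F7. The carboxylic acid out-competes the phenol as the nucleophile.
- LiBH4 in THF/MeOH removes the auxiliary, the nitrobenzoate and the isobutyrate together to give 19.

**Step 3 (reduction and acid closure).** Acid may leak to epipinoresinol, to the 2,5-diaryl-THF or to an aryltetralin.

- The fallback sets out from 7 and comes back at 9. It never opens the rings and never ionises C7.
- Excess DIBAL-H (CH2Cl2, −78 °C → −40 °C) reduces both lactones to lactols and cleaves both aryl esters. The product is the bis-lactol (9,9'-dihydroxy-(−)-pinoresinol, anomer mixture) F3.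
- Ionic hydrogenation (Et3SiH, BF3·OEt2, CH2Cl2, −78 °C) removes the two lactol oxygens through the C9/C9' oxocarbenium ions.
- The exo aryl groups set in step 2 are therefore simply retained in 9.

## Further compounds
F1 | step 2 | ethyl 3-[4-(isobutyryloxy)-3-methoxyphenyl]-3-oxopropanoate | CCOC(=O)CC(=O)c1ccc(OC(=O)C(C)C)c(OC)c1
F2 | step 2 | diethyl 2,3-bis[4-(isobutyryloxy)-3-methoxybenzoyl]succinate (stereolabile dl/meso mixture) | CCOC(=O)C(C(=O)c1ccc(OC(=O)C(C)C)c(OC)c1)C(C(=O)OCC)C(=O)c1ccc(OC(=O)C(C)C)c(OC)c1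
F3 | step 3 | 9,9'-dihydroxy-(−)-pinoresinol (bis-lactol, anomer mixture) | COc1cc([C@@H]2OC(O)[C@@H]3[C@H]2C(O)O[C@H]3c2ccc(O)c(OC)c2)ccc1O
F4 | step 6 | (4R)-4-benzyl-3-(bromoacetyl)-1,3-oxazolidin-2-one | O=C(CBr)N1[C@H](Cc2ccccc2)COC1=O
F5 | step 6 | (4R)-4-benzyl-3-{[(−)-pinoresinol-4-O-yl]acetyl}-1,3-oxazolidin-2-one | O=C(COc1ccc([C@@H]2OC[C@@H]3[C@H]2CO[C@H]3c2ccc(O)c(OC)c2)cc1OC)N1[C@H](Cc2ccccc2)COC1=O
F6 | step 6 | (4R)-4-benzyl-3-[(2R,3S)-3-hydroxy-3-[4-(isobutyryloxy)-3-methoxyphenyl]-2-((−)-pinoresinol-4-O-yl)propanoyl]-1,3-oxazolidin-2-one | COc1cc([C@H](O)[C@H](C(=O)N2[C@H](Cc3ccccc3)COC2=O)Oc2ccc([C@@H]3OC[C@@H]4[C@H]3CO[C@H]4c3ccc(O)c(OC)c3)cc2OC)ccc1OC(=O)C(C)C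
F7 | step 6 | (2R,3R)-3-(4-nitrobenzoyloxy) analogue of F6 (C7'' inverted) | COc1cc([C@@H](OC(=O)c2ccc(cc2)[N+](=O)[O-])[C@H](C(=O)N2[C@H](Cc3ccccc3)COC2=O)Oc2ccc([C@@H]3OC[C@@H]4[C@H]3CO[C@H]4c3ccc(O)c(OC)c3)cc2OC)ccc1OC(=O)C(C)C
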